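Readings and results are simulated for an exercise, and the scatter is random.

The alder run, charged with 0.70 M of substrate, and the elm run, charged with 1.1 M, end at 20.0 h on different percentages but on nearly the same amount outside target, and I build my reckoning on that.

| setting | alder | elm | flask |
|---|---|---|---|
| substrate | 0.70 M | 1.1 M | 0.50 M |
| remark | run made earlier | run made earlier |  |
| time |  |  | 15 h |

| run | time / h | target / % | isomer of the product / % | substrate / % |
|---|---|---|---|---|
| alder | 2.50 | 63.6 | 22.3 | 7.0 |
| alder | 6.00 | 73.6 | 17.6 | 5.7 |
| alder | 12.0 | 79.0 | 13.6 | 4.3 |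
| alder | 20.0 | 80.7 | 12.0 | 4.7 |
| elm | 2.50 | 66.8 | 21.1 | 6.8 |
| elm | 6.00 | 78.5 | 15.0 | 3.6 |
| elm | 12.0 | 85.3 | 10.2 | 3.5 |
| elm | 20.0 | 88.0 | 7.9 | 2.9 |

(each reading ± 0.3 percentage points)

- a reading or a percentage of target counts all its forms, free or not

* share of target in target plus isomer of the product at 30 s
* share of target in target plus isomer of the product at 15 h
* which of target and isomer of the product there is more of at 15 h

I work in powers of ten at 20.0 h. From alder to elm the logarithm of the charge rises by 0.196, and that of the percentage outside target falls by 0.206, so percentage times charge stays nearly constant: 0.135 M in alder, 0.132 M in elm. I call their mean L, 0.134 M, and the isomer's mean I, 0.0854 M. Dividing L by the flask's charge of 0.50 M gives 0.267, and this number N, the part of a charge that stays out of target late in a run, is what I carry. So at 15 h I expect target at 73.3% of the charge and isomer at 17.1%, a share of 81.1% with target ahead.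

One number is not quite enough. At 12.0 h the amounts outside target still stand apart, at 0.147 M in alder and 0.162 M in elm, and N says nothing about 30 s. There I go by the shares at 2.50 h, 74.0% and 76.0%, which rise afterwards, so I put the start below them.

The forecast says 67% at 30 s and 83% at 15 h, above my share, with target ahead, and reads the late drift thus: “this looks like a fading process rather than a true equilibrium”.

The flask gives 70.1% at 30 s and 80.9% at 15 h, with target at 72.9% and isomer at 17.2%.

    substrate ⇌ isomer of the product (K = 2.60, k = 1.90 × 10⁻⁴ s⁻¹)
    crystals ⇌ target, rate k2*(cs2 - [target]) while solid is left; crystals form when [target] > cs2 (solubility = 19.0 mM, k = 0.0100 s⁻¹)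
    substrate ⇌ dormant form (K = 0.530, k = 1.40 × 10⁻⁴ s⁻¹)
    substrate ⇌ target (K = 0.600, k = 4.50 × 10⁻⁴ s⁻¹)
    target ⇌ isomer of the product (k = 3.90 × 10⁻⁵ s⁻¹)

In the flask at 15.0 h, 27.1% of the charge stands outside target, against 26.7% from N, and crystals hold 69.1%. A neighbouring flask is like this one but charged with 0.12 M, so N becomes 1.11, above one: L exceeds that whole charge. At 15.0 h that neighbouring flask holds crystals 0%, target 12.7% and isomer 55.0%, a share of 18.8%.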